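The numbers in the tables are calculated from invented constants; scatter was added.

Leave the constants alone: these runs are too thin to give one worth carrying, so reckon with a ratio.

| flask | starting material | coupling partner | free catalyst | impurity | temperature | remark | time |
|---|---|---|---|---|---|---|---|
| gamma | 0.50 M | 1 M (fed, over 50 min) | 1.9 mM | 2.3 mM | −25 °C | run made earlier; the fed solution adds 1.0 times the starting volume |  |
| alpha | 0.50 M | 1 M (fed, over 50 min) | 2.8 mM | 2.3 mM | −8 °C | run made earlier; the fed solution adds 1.0 times the starting volume |  |
| epsilon | 0.50 M | 1 M (fed, over 50 min) | 5.6 mM | 2.3 mM | −25 °C | run made earlier; the fed solution adds 1.0 times the starting volume |  |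
| beta | 0.50 M | 1 M (fed, over 50 min) | 6.5 mM | 1.6 mM | −8 °C | run made earlier; the fed solution adds 1.0 times the starting volume |  |
| Sunday's | 0.50 M | 1.00 M (fed, over 50 min) | 6.5 mM | 2.3 mM |  | at −20 °C until 15 min, from then on at 5 °C; the fed solution adds 1.0 times the starting volume | 50 min |
| Tuesday's | 0.50 M | 1.00 M (fed, over 50 min) | 1.5 mM | 1.2 mM |  | at 5 °C throughout; the fed solution adds 1.0 times the starting volume | 50 min |

- gamma (time / min: product / %): 2.00: 0.5; 4.00: 0; 8.00: 0; 12.0: 0; 25.0: 0
- alpha (time / min: product / %): 1.00: 0; 3.00: 0; 6.00: 1.0; 12.0: 0.6; 15.0: 0.2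
- epsilon (time / min: product / %): 2.00: 0.1; 4.00: 0.1; 8.00: 0.7; 12.0: 0.2; 25.0: 0.9
- beta (time / min: product / %): 3.00: 0.1; 6.00: 1.8; 8.00: 2.7; 12.0: 5.1; 15.0: 6.3

(standard deviation of a reading: 0.5 percentage points)

- the winner by amount of product, in percent of the starting material charged; "neither" if no more than 2 percentage points parts them (Sunday's / Tuesday's / neither)
- how much product is there at the end, in percent of the starting material charged: Sunday's
- how much product is there at the end, in percent of the starting material charged: Tuesday's

- every charge counts on the volume at the start, and the solution that is fed holds the whole dose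
- a reading or a percentage of product counts all its forms, free or not

Use the bench rule first: impurity titrates free catalyst one to one, so subtract it. The gamma run, with 1.9 mM against 2.3 mM, never reads above 0.5 percentage points. The beta run, with 4.90 mM left over, reaches 6.3 % at 15.0 min. The epsilon run at −25 °C reads 0.9 % at 25.0 min, so count Sunday's cold stage as nothing.

Now integrate. Dosing is steady, so the partner in the flask grows with time; take the rate as proportional to it and to the excess, and product goes as time squared. The part of that integral earned after the change of temperature on Sunday's is 91.0 %. Sunday's then comes to 3.82 mM, and this is the warm catalyst: the excess of free catalyst over impurity, times the part of the integral earned at 5 °C. Tuesday's, warm throughout, has 0.300 mM. My reckoning: Sunday's wins by a factor 12.7.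

Find the border with impurity over catalyst. Sunday's stands at 0.354, Tuesday's at 0.800, the alpha run at 0.821. The alpha run never read above 1.0 %, and Tuesday's excess is smaller than alpha's. Trust Tuesday's figure least.

The forecast names Sunday's, with 70 % against 14 %, a factor 5.00, not my 12.7. Its ground: “So active catalyst ≈ free catalyst − impurity.”

The flasks give Sunday's as winner, 33.8 % against 1.88 %, a factor 18.0 where the warm catalyst gave 12.7.

    coupling partner + catalyst intermediate → free catalyst + product (k = 0.680 M⁻¹ s⁻¹, Ea = 43.0 kJ mol⁻¹)
    free catalyst + product ⇌ idle complex, settled at all times (K = 1.70 M⁻¹, ΔH = −39.0 kJ mol⁻¹)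
    starting material + free catalyst ⇌ free catalyst + open intermediate (K = 8.10, k = 0.0230 M⁻¹ s⁻¹, Ea = 39.0 kJ mol⁻¹, ΔH = −87.0 kJ mol⁻¹)
    free catalyst + impurity → spent catalyst (k = 41.0 M⁻¹ s⁻¹, Ea = 38.0 kJ mol⁻¹)
    free catalyst + open intermediate ⇌ catalyst intermediate (K = 6.40 M⁻¹, k = 0.170 M⁻¹ s⁻¹, Ea = 52.0 kJ mol⁻¹, ΔH = −18.0 kJ mol⁻¹)
    (constants at −20 °C)

Take one difference between the flasks, the charge of free catalyst: Tuesday's run at Sunday's 6.5 mM, with its own 1.2 mM impurity and 5 °C kept, gives 50.1 % instead of 1.88 %. Read that as a part of the difference between the two flasks, no more. For a neighbour of Sunday's with 2.60 mM free catalyst and the rest held, warm catalyst is 0.273 mM, which scales Sunday's result to 2.42 %; the computed flask gives 1.08 %.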